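**Strategy.** The target is a twofold-symmetric dimer: two identical 2-isobutyryl-4,4-dimethylcyclohexane-1,3,5-trione (filicinic acid) rings A and B, joined through their C6 atoms by one CH2. Each ring is treated as a tetraketide in disguise: its acyl-bearing carbon C2 is a diketonate carbanion, and C3–C4(CH3)2–C5 is a non-enolisable dimethylmalonyl unit. The key step copies the polyketide-synthase Claisen cyclisation and closes each ring at C2–C3 in one pot: the dianion of 5-methylhexane-2,4-dione is acylated by dimethyl dimethylmalonate, and the resulting open-chain triketo ester polyanion cyclises to isobutyrylfilicinic acid. Formaldehyde then joins two such rings at C6.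

Key step: step 1

Remark: the target has no stereocentre. Compounds 3 to 7 are enolised polycarbonyl compounds, each drawn as one of its rapidly interconverting tautomers. Ring numbering: C1 = ring C=O between C2 and C6, C2 = acyl-bearing carbon, C3 and C5 = enolised carbonyl carbons, C4 = C(CH3)2, C6 = carbon that carries H in 4 and the bridging CH2 in 7.

**Step 1**
Reactants: 1 5-methylhexane-2,4-dione; 2 dimethyl 2,2-dimethylpropanedioate (dimethyl dimethylmalonate)
Product: 4 isobutyrylfilicinic acid (3,5-dihydroxy-4,4-dimethyl-2-(2-methylpropanoyl)cyclohexa-2,5-dien-1-one), via triketo ester polyanion 3 (not isolated)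
Conditions: LiN(iPr)2 (3.3 equiv), THF, −78 → 0 °C; then 2 (1.2 equiv), 0 °C → reflux; then 2 M HCl
Reagents that add atoms: none
Why: The dianion of 1, formed kinetically at the CH3 group and not at the isopropyl methine, should attack one ester of 2 through its terminal carbon (intermolecular Claisen acylation, forming C5–C6) to give the polyanion of triketo ester 3, whose internal diketonate carbon (future C2) then attacks the remaining ester carbonyl (future C3) and expels methoxide in an intramolecular Claisen (Dieckmann-type) condensation. The closest known reaction types are the acylation of β-diketone dianions by non-enolisable esters to 1,3,5-triketones and the base-mediated Claisen cyclisation of 3,5,7-triketo esters to acylphloroglucinols, the laboratory counterpart of the polyketide-synthase ring closure. The six-membered ring closes in the 6-(enolendo)-exo-trig mode at the ester carbonyl. No stereocentre is formed and the product is achiral. C- over O-acylation in the ring closure should be settled thermodynamically, because methoxide reopens any pyran-2,4-dione enol lactone whereas the carbocycle is trapped as the dianion of a vinylogous acid, and an aldol-type closure is excluded because C4 is quaternary, its gem-dimethyl group also bringing the chain ends together. Mono- rather than double acylation of 2 is secured by the intramolecular closure outrunning a second intermolecular attack on a hindered ester and by the slight excess of 2.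

**Step 2**
Reactants: 4 isobutyrylfilicinic acid (two equivalents)
Product: 7 6,6'-methylenebis[3,5-dihydroxy-4,4-dimethyl-2-(2-methylpropanoyl)cyclohexa-2,5-dien-1-one] (target), via hydroxymethyl adduct 5 (not isolated), via methylidene trione 6 (not isolated)
Conditions: 37% aq. CH2O (0.5 equiv per 4), 1% aq. KOH, rt; then 1 M HCl
Reagents that add atoms: formaldehyde (37% aqueous solution), C=O
Why: Base-mediated methylene bridging of acylfilicinic acids is known chemistry (Knoevenagel-type hydroxymethylation at C6 to 5, dehydration to the methylidene trione 6, Michael addition of a second molecule of 4), and C6 is the only nucleophilic ring carbon left because C2 is acylated and C4 is quaternary; no stereocentre is formed.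

**Compound list**
1 | 5-methylhexane-2,4-dione | CC(C)C(=O)CC(C)=O | starting material
2 | dimethyl 2,2-dimethylpropanedioate (dimethyl dimethylmalonate) | COC(=O)C(C)(C)C(=O)OC | starting material
3 | methyl 2,2,8-trimethyl-3,5,7-trioxononanoate (present in the flask as its lithium polyanion) | COC(=O)C(C)(C)C(=O)CC(=O)CC(=O)C(C)C | intermediate
4 | isobutyrylfilicinic acid, 3,5-dihydroxy-4,4-dimethyl-2-(2-methylpropanoyl)cyclohexa-2,5-dien-1-one | CC(C)C(=O)C1=C(O)C(C)(C)C(O)=CC1=O | intermediate
5 | 3,5-dihydroxy-6-(hydroxymethyl)-4,4-dimethyl-2-(2-methylpropanoyl)cyclohexa-2,5-dien-1-one | CC(C)C(=O)C1=C(O)C(C)(C)C(O)=C(CO)C1=O | intermediate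
6 | 5-hydroxy-6,6-dimethyl-2-methylidene-4-(2-methylpropanoyl)cyclohex-4-ene-1,3-dione | CC(C)C(=O)C1=C(O)C(C)(C)C(=O)C(=C)C1=O | intermediate
7 | 6,6'-methylenebis[3,5-dihydroxy-4,4-dimethyl-2-(2-methylpropanoyl)cyclohexa-2,5-dien-1-one] | CC(C)C(=O)C1=C(O)C(C)(C)C(O)=C(CC2=C(O)C(C)(C)C(O)=C(C(=O)C(C)C)C2=O)C1=O | target

Total step count: 2
Longest linear sequence: 2

**Steps most likely to fail** (the route has only two steps, so both are ranked)

1. Step 1. The intermolecular acylation at the neopentyl-type ester carbonyl may be slow, so that proton transfer quenches the dianion or a second dianion attacks the remaining ester. The ring closure may also stall at the open-chain polyanion or divert to O-acylation. Fallback, setting out from 1 and coming back at 4: the two C–C bond formations are separated and the first is run without a strong base present. The dianion of 1 (LiN(iPr)2, THF, −78 → 0 °C) is trapped on both oxygens with Me3SiCl to give the bis(silyl enol ether) (3Z)-5-methyl-2,4-bis(trimethylsilyloxy)hexa-1,3-diene F1. F1 is C-acylated at its terminal CH2 by commercially available methyl 3-chloro-2,2-dimethyl-3-oxopropanoate (CH2Cl2, −78 °C → rt, then aqueous work-up), a Mukaiyama-type acylation of a silyl enol ether by an acid chloride, which should give triketo ester 3 as an isolated compound. Compound 3 is then cyclised in a separate Claisen step under protic, equilibrating conditions (NaOMe, MeOH, reflux, then HCl) to 4, so the same ring bond is still made by ring closure.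

2. Step 2. The condensation may stop at the hydroxymethyl stage, the methylidene intermediate may be consumed by water or by oligomerisation before a second molecule of 4 captures it, and prolonged contact with alkali may cause retro-Claisen loss of the acyl group. Fallback, setting out from 4 and coming back at 7: the electrophilic half is made as a stable Mannich base and united with the nucleophilic half without aqueous alkali. One portion of 4 is aminomethylated at C6 with dimethylmethylideneammonium iodide (CH2Cl2, rt) to the Mannich base 6-[(dimethylamino)methyl]-3,5-dihydroxy-4,4-dimethyl-2-(2-methylpropanoyl)cyclohexa-2,5-dien-1-one F2. F2 and one equivalent of 4 are heated in ethanol at reflux; F2 should lose dimethylamine to release 6 slowly, and 4 captures it by Michael addition to give 7.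

**Further compounds**
F1 | step 1 | (3Z)-5-methyl-2,4-bis(trimethylsilyloxy)hexa-1,3-diene | CC(C)/C(O[Si](C)(C)C)=C/C(=C)O[Si](C)(C)C
F2 | step 2 | 6-[(dimethylamino)methyl]-3,5-dihydroxy-4,4-dimethyl-2-(2-methylpropanoyl)cyclohexa-2,5-dien-1-one | CC(C)C(=O)C1=C(O)C(C)(C)C(O)=C(CN(C)C)C1=O
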